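**Retrosynthetic overview**
1. Hydroquinone 20 ⇐ phenol 18 by late para-oxygenation; the arene comes from o-cresol.
2. 18 ⇐ α-bromo ketone 11 + (E)-alkenylzirconocene from arylbutyne 16 (Ni C(sp3)–C(sp2) coupling, no enolate).
3. 11 ⇐ cyclobutane photoadduct 8 (LiCH2Br acylation, loss of menthone, retro-aldol ring opening: de Mayo logic).
4. 8 ⇐ key [2+2] photocycloaddition of chiral spirodioxinone 6 with symmetric 1,2-dimethylcyclopentene 7; both quaternary centres are set in this one step.
5. Ring order: dioxinone (step 2) → cyclobutane (step 3, opened again in step 4); the cyclopentane and benzene rings are bought in.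

Assumption: 4-methylpent-3-enoic acid, 1,2-dimethylcyclopentene, (-)-menthone and 1-bromobut-2-yne are taken as catalogue chemicals.

**Route**

Step 1
Reactants: 1 4-methylpent-3-enoic acid; 2 Meldrum's acid
Product: 3 5-(1-hydroxy-4-methylpent-3-en-1-ylidene)-2,2-dimethyl-1,3-dioxane-4,6-dione
Conditions: DCC (1.1 equiv), DMAP (1.5 equiv), CH2Cl2, 0 °C → rt; 1 M KHSO4 wash
Reagents that add atoms: none
Why: Carbodiimide C-acylation of Meldrum's acid (Yonemitsu-type) gives the enolised acyl Meldrum's acid, and because the product is held as its DMAP enolate salt the skipped alkene stays out of conjugation; no stereocentre is formed.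

Step 2
Reactants: 3 acyl Meldrum's acid; 4 (-)-menthone
Product: 6 (6R,7S,10R)-7-isopropyl-10-methyl-4-(3-methylbut-2-en-1-yl)-1,5-dioxaspiro[5.5]undec-3-en-2-one, via acylketene 5 (not isolated)
Conditions: 4 (3 equiv), toluene, 110 °C, 2 h; chromatography (separate spiro epimers, recover 4)
Reagents that add atoms: none
Why: Thermal retro-[4+2] of the acyl Meldrum's acid (loss of acetone and CO2) gives acylketene 5, which is trapped by the menthone carbonyl in a hetero-Diels–Alder reaction to build the dioxinone; the menthane centres are carried over unchanged and the new spiro centre forms as two epimers, of which the (6R) epimer is isolated.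

Step 3 (key step)
Reactants: 6 spirodioxinone; 7 1,2-dimethylcyclopent-1-ene
Product: 8 cis-anti-cis cyclobutane photoadduct (spiro-menthylidene ketal; all four cyclobutane centres R)
Conditions: 7 (15 equiv), hν (300 nm, Pyrex), MeCN/acetone 9:1, –20 °C; chromatography
Reagents that add atoms: none
Why: Dioxinone–alkene [2+2] photocycloaddition (first half of a de Mayo sequence), in which the triplet enone adds suprafacially across the tetrasubstituted C=C so that both methyl-bearing quaternary centres arise cis in one step, and the mirror symmetry of 7 is broken because the unsymmetrical C3=C4 unit of 6 lies across the alkene on the dioxinone face syn to C11H2 (anti to the isopropyl-bearing C7) in the exo (cis-anti-cis) orientation, the minor diastereomers being removed at this stage.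

Step 4
Reactants: 8 photoadduct
Product: 11 1-[(1R,2R)-2-(3-bromo-2-oxopropyl)-1,2-dimethylcyclopentyl]-4-methylpent-3-en-1-one, via lithium hemiketal alkoxide 9 (not isolated), via cyclobutanol 10 (not isolated)
Conditions: CH2Br2 (3 equiv), MeLi·LiBr (2.5 equiv, slow addition), THF/Et2O, –78 °C; AcOH, –78 °C → rt
Reagents that add atoms: dibromomethane BrCBr
Why: Carbenoid homologation of a lactone with in situ LiCH2Br (single addition, tetrahedral alkoxide 9 stable at –78 °C) followed on protonation by collapse of the hemiketal, loss of menthone and strain-driven retro-aldol opening of cyclobutanol 10 (de Mayo fragmentation) under neutral conditions, which unveils both ketones without base and leaves the two quaternary centres untouched.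

Step 5
Reactants: 12 o-cresol
Product: 13 2-bromo-6-methylphenol
Conditions: NBS (1.0 equiv), i-Pr2NH (10 mol %), CH2Cl2, 0 °C → rt
Reagents that add atoms: N-bromosuccinimide O=C1CCC(=O)N1Br
Why: Amine-mediated ortho-selective electrophilic bromination of a phenol (the N-bromoamine delivers bromine to the hydrogen-bonded ortho position), so the 6-bromo isomer is formed in preference to the para isomer.

Step 6
Reactants: 13 2-bromo-6-methylphenol; 14 1-bromobut-2-yne
Product: 16 2-(but-2-yn-1-yl)-6-methylphenol, via dilithiated phenoxide 15 (not isolated)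
Conditions: n-BuLi (2.2 equiv), THF, –78 → 0 °C; CuBr·SMe2 (10 mol %), 14 (1.1 equiv), –40 → 0 °C; 1 M HCl
Reagents that add atoms: none
Why: O-deprotonation and Br/Li exchange give dianion 15, whose aryl–Li end undergoes copper-catalysed SN2 alkylation by the primary propargylic bromide much faster than the lithium phenoxide oxygen reacts, giving the 1-aryl-2-butyne.

Step 7
Reactants: 11 bromomethyl ketone; 16 2-(but-2-yn-1-yl)-6-methylphenol
Product: 18 1-{(1R,2R)-2-[(4E)-6-(2-hydroxy-3-methylphenyl)-4-methyl-2-oxohex-4-en-1-yl]-1,2-dimethylcyclopentyl}-4-methylpent-3-en-1-one, via alkenylzirconocene 17 (not isolated)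
Conditions: 16 (1.4 equiv), Cp2Zr(H)Cl (2.2 equiv per 16), THF, 45 °C, 1 h; then 11, NiCl2·glyme (5 mol %), 4,4'-di-tert-butyl-2,2'-bipyridine (6 mol %), DME/THF, 10 °C → rt; aq. NH4Cl
Reagents that add atoms: none
Why: Schwartz hydrozirconation (syn addition, zirconium settling on the methyl-bearing alkyne carbon under equilibrating conditions, the first equivalent masking ArOH as ArO–Zr) followed by nickel-catalysed cross-coupling of the alkenylzirconocene with the primary α-bromo ketone (radical-type C(sp3)–C(sp2) coupling), which transfers the alkenyl group with retention to give the (E)-β,γ-enone and, being enolate-free, cannot move either skipped enone into conjugation.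

Step 8
Reactants: 18 phenol
Product: 20 1-{(1R,2R)-2-[(4E)-6-(2,5-dihydroxy-3-methylphenyl)-4-methyl-2-oxohex-4-en-1-yl]-1,2-dimethylcyclopentyl}-4-methylpent-3-en-1-one (target), via quinone 19 (not isolated)
Conditions: (KSO3)2NO (2.5 equiv), KH2PO4 buffer, acetone/H2O, 0 °C → rt; then aq. Na2S2O4, Et2O, Ar
Reagents that add atoms: Fremy's salt (potassium nitrosodisulfonate) [K+].[K+].[O]N(S(=O)(=O)[O-])S(=O)(=O)[O-]
Why: Teuber oxidation of the 2,6-dialkylphenol with Fremy's radical gives the para-quinone 19 regiospecifically (the para position is the only free activated site) and dithionite reduction in the same work-up gives the hydroquinone, no stereocentre being involved.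

**Compound list**
1 | 4-methylpent-3-enoic acid | CC(C)=CCC(=O)O | starting material
2 | Meldrum's acid (2,2-dimethyl-1,3-dioxane-4,6-dione) | CC1(C)OC(=O)CC(=O)O1 | starting material
3 | 5-(1-hydroxy-4-methylpent-3-en-1-ylidene)-2,2-dimethyl-1,3-dioxane-4,6-dione | CC(C)=CCC(O)=C1C(=O)OC(C)(C)OC1=O | intermediate
4 | (-)-menthone, (2S,5R)-2-isopropyl-5-methylcyclohexan-1-one | C[C@@H]1CC[C@H](C(=O)C1)C(C)C | starting material
5 | 6-methylhepta-1,5-diene-1,3-dione (acylketene, not isolated) | CC(C)=CCC(=O)C=C=O | intermediate
6 | (6R,7S,10R)-7-isopropyl-10-methyl-4-(3-methylbut-2-en-1-yl)-1,5-dioxaspiro[5.5]undec-3-en-2-one | CC(C)=CCC1=CC(=O)O[C@]2(O1)C[C@H](C)CC[C@H]2C(C)C | intermediate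
7 | 1,2-dimethylcyclopent-1-ene | CC1=C(C)CCC1 | starting material
8 | cis-anti-cis [2+2] adduct of 6 and 7: cyclobutane whose O-bearing carbon (carrying the 3-methylbut-2-enyl group) is bonded to one CMe and whose CH–C(=O)O carbon is bonded to the other CMe; ring fusions cis, methyls syn to the dioxanone ring, four cyclobutane centres R, spiro centre R, menthane as in 6 | CC(C)=CC[C@@]12O[C@@]3(OC(=O)[C@@H]1[C@@]1(C)CCC[C@]12C)C[C@H](C)CC[C@H]3C(C)C | intermediate
9 | lithium hemiketal alkoxide from addition of LiCH2Br to the lactone C=O of 8 (new carbinol centre unassigned, not isolated) | CC(C)=CC[C@@]12O[C@@]3(OC([O-])(CBr)[C@@H]1[C@@]1(C)CCC[C@]12C)C[C@H](C)CC[C@H]3C(C)C.[Li+] | intermediate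
10 | 2-bromo-1-[(1R,5R,6R,7R)-6-hydroxy-1,5-dimethyl-6-(3-methylbut-2-en-1-yl)bicyclo[3.2.0]heptan-7-yl]ethan-1-one (not isolated) | CC(C)=CC[C@@]1(O)[C@H](C(=O)CBr)[C@@]2(C)CCC[C@@]12C | intermediate
11 | 1-[(1R,2R)-2-(3-bromo-2-oxopropyl)-1,2-dimethylcyclopentyl]-4-methylpent-3-en-1-one | CC(C)=CCC(=O)[C@]1(C)CCC[C@]1(C)CC(=O)CBr | intermediate
12 | o-cresol (2-methylphenol) | Cc1ccccc1O | starting material
13 | 2-bromo-6-methylphenol | Cc1cccc(Br)c1O | intermediate
14 | 1-bromobut-2-yne | CC#CCBr | starting material
15 | lithium 2-lithio-6-methylphenolate (not isolated) | [Li]c1cccc(C)c1[O-].[Li+] | intermediate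
16 | 2-(but-2-yn-1-yl)-6-methylphenol | CC#CCc1cccc(C)c1O | intermediate
17 | (E)-alkenylzirconocene chloride from 16, Zr on the methyl-bearing carbon and trans to CH2Ar, phenol oxygen also bound to Cp2ZrCl (Cp drawn σ-bonded, not isolated) | C/C(=C\Cc1cccc(C)c1O[Zr](Cl)(C1C=CC=C1)C1C=CC=C1)[Zr](Cl)(C1C=CC=C1)C1C=CC=C1 | intermediate
18 | 1-{(1R,2R)-2-[(4E)-6-(2-hydroxy-3-methylphenyl)-4-methyl-2-oxohex-4-en-1-yl]-1,2-dimethylcyclopentyl}-4-methylpent-3-en-1-one | CC(C)=CCC(=O)[C@]1(C)CCC[C@]1(C)CC(=O)C/C(C)=C/Cc1cccc(C)c1O | intermediate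
19 | 2-methyl-6-substituted 1,4-benzoquinone corresponding to 20 (not isolated) | CC(C)=CCC(=O)[C@]1(C)CCC[C@]1(C)CC(=O)C/C(C)=C/CC1=CC(=O)C=C(C)C1=O | intermediate
20 | 1-{(1R,2R)-2-[(4E)-6-(2,5-dihydroxy-3-methylphenyl)-4-methyl-2-oxohex-4-en-1-yl]-1,2-dimethylcyclopentyl}-4-methylpent-3-en-1-one (CNP0294415.1) | CC(C)=CCC(=O)[C@]1(C)CCC[C@]1(C)CC(=O)C/C(C)=C/Cc1cc(O)cc(C)c1O | target

**Totals and risk**

Total step count: 8. Longest linear sequence: 6 steps (1 → 2 → 3 → 4 → 7 → 8).

The three steps most likely to fail:

Step 3 (key photocycloaddition). The risks are a modest face or exo/endo preference with a tetrasubstituted alkene, hydrogen-transfer by-products from the 1,4-biradical, and side reactions of the skipped diene in 6. The sense of facial induction by the menthone ketal is an expectation, not a certainty; if the other face reacts, the (6S) spiro epimer from step 2 is used instead. Fallback, setting out from 3 and returning at 11: heating 3 with acetone in toluene gives the achiral acetonide dioxinone 2,2-dimethyl-6-(3-methylbut-2-en-1-yl)-4H-1,3-dioxin-4-one F1. Irradiating F1 with 7 gives the racemic cis-anti-cis acetonide photoadduct F2, which has only two diastereomers to separate. Carbenoid treatment as in step 4 gives the racemic bromomethyl ketone F3, and preparative chromatography on a chiral stationary phase delivers 11. This replaces auxiliary control by racemic synthesis and resolution.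

Step 4 (carbenoid addition and fragmentation). The risks are early collapse of the tetrahedral intermediate with a second carbenoid addition, and Favorskii-type loss of the bromo enolate. Fallback, setting out from 8 and returning at 11: dimethylsulfoxonium methylide (Me3S(O)I, KOt-Bu, THF, 0 °C) acylates once at the lactone. Menthone loss and retro-aldol follow, and the product rests as the stabilised β-keto sulfoxonium ylide F4. Treating F4 with HBr (1 equiv, THF, 0 → 40 °C) gives 11 with loss of DMSO. A stabilised ylide therefore stands in for the unstable carbenoid.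

Step 7 (hydrozirconation and Ni coupling). The risks are the regiopurity of hydrozirconating an internal alkyne, the use of a primary α-bromo dialkyl ketone, and the Zr-bound aryloxide. Fallback, setting out from 8 and 16 and returning at 18: MeLi (1.05 equiv, –78 °C, AcOH quench) opens 8 to the methyl ketone 1-[(1R,2R)-1,2-dimethyl-2-(2-oxopropyl)cyclopentyl]-4-methylpent-3-en-1-one F5. Compound 16 is converted by Cp2Zr(H)Cl then I2 into the vinyl iodide (E)-2-(3-iodobut-2-en-1-yl)-6-methylphenol F6. Pd-catalysed α-alkenylation of the lithium enolate of F5 with F6 (excess LiHMDS, Pd2(dba)3/P(t-Bu)3, THF, rt; cold AcOH quench) gives 18. The polarity is inverted: the ketone becomes the nucleophile. The cost is that the skipped enone sits as its dienolate during the coupling, which could erode its position and the E geometry of the alkene.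

Further compounds
F1 | step 3 | 2,2-dimethyl-6-(3-methylbut-2-en-1-yl)-4H-1,3-dioxin-4-one | CC(C)=CCC1=CC(=O)OC(C)(C)O1
F2 | step 3 | racemic cis-anti-cis acetonide photoadduct of F1 and 7 (both enantiomers written) | CC(C)=CC[C@@]12OC(C)(C)OC(=O)[C@@H]1[C@@]1(C)CCC[C@]12C.CC(C)=CC[C@]12OC(C)(C)OC(=O)[C@H]1[C@]1(C)CCC[C@@]12C
F3 | step 3 | racemic 1-[2-(3-bromo-2-oxopropyl)-1,2-dimethylcyclopentyl]-4-methylpent-3-en-1-one, cis-dimethyl (both enantiomers written) | CC(C)=CCC(=O)[C@]1(C)CCC[C@]1(C)CC(=O)CBr.CC(C)=CCC(=O)[C@@]1(C)CCC[C@@]1(C)CC(=O)CBr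
F4 | step 4 | dimethylsulfoxonium 3-[(1R,2R)-1,2-dimethyl-2-(4-methylpent-3-enoyl)cyclopentyl]-2-oxopropylide | CC(C)=CCC(=O)[C@]1(C)CCC[C@]1(C)CC(=O)C=S(C)(C)=O
F5 | step 7 | 1-[(1R,2R)-1,2-dimethyl-2-(2-oxopropyl)cyclopentyl]-4-methylpent-3-en-1-one | CC(C)=CCC(=O)[C@]1(C)CCC[C@]1(C)CC(C)=O
F6 | step 7 | (E)-2-(3-iodobut-2-en-1-yl)-6-methylphenol | C/C(I)=C\Cc1cccc(C)c1O
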